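Violet holds 1.57 times the racemization catalyst of green, yet after 40.0 h the two have converted 59.7% and 61.5% of their substrate, about the same. I therefore carry their mean of 60.6% to the flask, although its 50 µM of catalyst lies below both runs.

| setting | green | violet | flask |
|---|---|---|---|
| left-handed substrate | 10 mM | 10 mM | 10 mM |
| right-handed substrate | 10 mM | 10 mM | 10 mM |
| reagent | 40 mM | 40 mM | 40.0 mM |
| racemization catalyst | 70 µM | 110 µM | 50 µM |
| added ligand | 0.18 mM | 0.18 mM | 0.18 mM |
| remark | run made earlier | run made earlier |  |
| time |  |  | 40 h |

| run | time / h | left-handed product / % | right-handed product / % |
|---|---|---|---|
| green | 4.00 | 7.2 | 4.2 |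
| green | 10.0 | 14.7 | 7.9 |
| green | 20.0 | 25.4 | 17.8 |
| green | 30.0 | 30.3 | 21.1 |
| green | 40.0 | 33.1 | 26.6 |
| violet | 3.00 | 4.5 | 1.7 |
| violet | 6.00 | 11.4 | 6.7 |
| violet | 12.0 | 16.7 | 12.6 |
| violet | 20.0 | 27.5 | 16.1 |
| violet | 40.0 | 34.9 | 26.6 |

(standard deviation of a reading: 1 percentage point)

- reagent is single-handed; left-handed substrate and right-handed substrate are mirror images of each other, charged as a racemate, each of them at the stated concentration
- what was read earlier has a scatter of 1 percentage point, one standard deviation
- an excess is the difference of the two amounts in percent of their sum
- an excess is below zero if the other one leads
- the handed part of reagent does not stay in what it makes, so the products of the two hands are mirror images too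

* excess of left-handed product over right-handed product in the product at 2.0 h
* excess of left-handed product over right-handed product in the product at 40 h
* part of the left-handed substrate and right-handed substrate charged together that has reacted at 40 h

I follow one substrate molecule to its fork with the reagent and ask for the selectivity factor s, the rate at which reagent takes left-handed substrate over the rate at which it takes right-handed substrate at equal concentrations, which I read as 1.98. My first way reads it from the earliest points of both runs pooled, where the substrates are still nearly equal, and gives that 1.98, a loose reading, since violet's right-handed product of 1.7% carries a scatter of 1 percentage point. It makes fresh product an excess of 33.0%, which I expect at 2.0 h.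

My second way assumes that every substrate and product molecule keeps its hand, so that the logarithm of left-handed substrate remaining over that of right-handed substrate remaining equals s, with both remainders taken from the product readings. Pooled, this gives 1.82 at 20.0 h but 1.50 at 40.0 h, so it sinks. Reagent stands in both rates, so its running down leaves s unchanged, and I conclude that the second way cheats; my guess, which these readings do not separate from substrate changing hand, is that left-handed product has a fork of its own, leaking into right-handed product. I keep the early s and read the late excess directly from the pooled runs, 12.2%.

The forecast gives 30%, where I expect 33.0%, then 12% and 60%, holding, unlike my guess, that the excess “decays like an ordinary kinetic resolution”. The flask gives 33.4%, 14.2% and 61.2%.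

    left-handed substrate + racemization catalyst ⇌ right-handed substrate + racemization catalyst, rate k1*[racemization catalyst]*[left-handed substrate] forward; the back reaction follows from the equilibrium constant (k = 0.100 M⁻¹ s⁻¹)
    left-handed product ⇌ right-handed product (k = 2.10 × 10⁻⁶ s⁻¹)
    2 racemization catalyst ⇌ resting dimer, settled at all times (K = 2.00 × 10⁶ M⁻¹)
    reagent + right-handed substrate → right-handed product (k = 1.40 × 10⁻⁴ M⁻¹ s⁻¹)
    racemization catalyst + added ligand ⇌ idle complex (K = 1700 M⁻¹, k = 3.50 M⁻¹ s⁻¹)
    reagent + left-handed substrate → left-handed product (k = 2.90 × 10⁻⁴ M⁻¹ s⁻¹)

The two products relax into each other with a half-life of 45.8 h, both ways together, by this step alone, and I test s on the substrates of the flask: from 26% of left-handed substrate left at 40 h, s gives 50.6% of right-handed substrate, and 51% stands there. The neighbouring flask, with c(reagent) at 68 mM, reaches 79.8% conversion and an excess of 8.12%, less than in the flask. Its 9.5% of left-handed substrate left gives 30.5% of right-handed substrate, and 31% stands there.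

The readings were computed for substances that don't exist, and the scatter is random.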